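The data were generated by integration for substances that don't exist; noise was put on by code.

The leftover of left-handed substrate, as a fraction of its own charge, shows how far a flask has run. That substrate is half of what is charged, so each product reading gives the leftover directly.

| setting | violet | red | south | north-east |
|---|---|---|---|---|
| left-handed substrate | 1.5 M | 1.5 M | 1.5 M | 1.5 M |
| right-handed substrate | 1.5 M | 1.5 M | 1.5 M | 1.5 M |
| gas | 200 mM (held) | 200 mM (held) | 200 mM (held) | 200 mM (held) |
| catalyst | 21 mM | 33 mM | 15 mM | 15 mM |
| temperature | 95 °C | 115 °C | 100 °C | 130 °C |
| remark | run made earlier | run made earlier |  |  |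
| time |  |  | 6.0 d | 6.0 d |

| run | time / d | left-handed product / % |
|---|---|---|
| violet | 0.625 | 9.3 |
| violet | 1.25 | 17.8 |
| violet | 2.08 | 24.6 |
| violet | 3.00 | 31.8 |
| violet | 4.00 | 32.4 |
| violet | 5.00 | 38.9 |
| red | 0.125 | 4.0 |
| red | 0.417 | 20.9 |
| red | 0.625 | 28.6 |
| red | 1.04 | 37.8 |
| red | 1.25 | 40.2 |
| red | 2.08 | 49.6 |
| red | 2.50 | 48.7 |

(each reading ± 1 percentage point)

1. the flask that comes out highest in amount of left-handed product, in percent of the left-handed substrate and right-handed substrate together charged, or "all alike" when all lie within 1.5 percentage points (south / north-east / all alike)
2. left-handed product at the end, in percent of the left-handed substrate and right-handed substrate together charged, south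
3. left-handed product at the end, in percent of the left-handed substrate and right-handed substrate together charged, north-east

- catalyst is single-handed; left-handed substrate and right-handed substrate are mirror images of each other, charged as a racemate, each of them at the stated concentration
- the earlier runs were read with a standard deviation of 1 percentage point
- at the start none of the gas is in solution

How many half-lives has each run lived? Violet's last reading leaves 22.2%, which is 2.17 half-lives and a half-life of 2.30 d. Red's reading at 1.25 d leaves 19.6%, a half-life of 0.532 d. A steady half-life assumes pseudo-first-order decay.

What remains once catalyst is taken out? Half-life times catalyst fraction (catalyst over the left-handed substrate charge) is the half-life dose: 0.0322 d for violet, 0.0117 d for red. These are readings, and they carry the scatter. Spaced evenly in the logarithm between the two temperatures, the half-life dose at south's temperature is 0.0250 d, and extrapolated to north-east's it is 0.00547 d.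

How many half-lives fit into 6.0 d? By this reckoning south gets 2.40, which leaves 18.9% of its left-handed substrate and gives left-handed product at 40.5% of the whole charge. North-east gets 11.0, which leaves 0.0498%.

The forecast, reckoned separately, names north-east, with south at 41.5% (36% to 46%) and north-east at 49.5% (44% to 52%). It warns that “Temperature and catalyst are confounded across the two runs”. Its south figure of 41.5% stands above the 40.5% reckoned here.

South gives 41.7% and north-east 50.0%, so north-east comes out above south.

    coupling partner + catalyst + left-handed substrate → catalyst + left-handed product (k = 0.280 L² mol⁻² min⁻¹, Ea = 47.0 kJ mol⁻¹)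
    coupling partner + catalyst + right-handed substrate → catalyst + right-handed product (k = 0.120 L² mol⁻² min⁻¹, Ea = 46.0 kJ mol⁻¹)
    gas ⇌ coupling partner, rate k3*(csat - [coupling partner]) (kL = 0.0250 min⁻¹)
    catalyst ⇌ dormant form (K = 2.90, k = 0.00970 min⁻¹, Ea = 117 kJ mol⁻¹, ΔH = −45.0 kJ mol⁻¹)
    (constants at 100 °C)

In south, the half-life of left-handed substrate by its coupling step stands at 2.3 d at the end; 6.0 d is 2.61 times that end value, and 17% of the charge of left-handed substrate is left. As a dose, that half-life is 0.0229 d, beside the 0.0250 d reckoned from violet and red. A further flask like south, with 0.0037 M of catalyst, gets a half-life of 10.1 d from that reckoned dose, hence 0.592 half-lives and a leftover of 66.3%. That flask still holds 63% of its charge of left-handed substrate at the end.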